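**Plan (labdane numbering, C1–C20, is used for all compounds)**
1. Retrosynthesis of the side rings: the C15–O bond of the spiro lactone is cut (Baeyer–Villiger logic) to a C13 spiro-cyclobutanone, and this to a C13 exo-enol ether made from a 9α,13-lactone. C17 is removed as MeMgBr. C9–O and C9–C11 are cut at the α′ position of a ring B enone that is stored as the 19,6β-lactone.
2. Ring A is then cut at C1–C2 and C3–C4. The unsubstituted C2–C3 bridge lies between C4, which is α to the carboxyl carbon C19 (a malonate carbanion), and C1, which sits on quaternary C10 (a non-enolisable aldehyde). One vinylphosphonium salt can therefore join both ends in one flask by Michael addition and Wittig closure.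
3. Forward order: ring B from meso cyclohexene diacetate (steps 1–8), ring A by the annulation (step 9), the 19,6β-lactone ring by dehydrogenation and carboxylate addition (step 13), the tetrahydrofuran ring as a 9α,13-lactone (step 17), the spiro lactone last (steps 19–21).
4. Stereochemistry: C5 from the chiral palladium ligand; C10 by cuprate attack trans to the C5 group; C4 by α-face methylation; C6 by intramolecular delivery from the 4β-carboxyl; C9 by α-face enolate hydroxylation; C8 by equatorial Grignard attack; C13 by a catalyst-controlled desymmetrising Baeyer–Villiger oxidation.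

Key step: step 9

Assumption: the sense of induction of the two chiral catalysts ((S,S)-Trost ligand in step 2, (R)-phosphoric acid in step 21) is taken as drawn; if either proves opposite, the enantiomeric catalyst is used.

Step 1
Reactants: 1 cyclohexa-1,3-diene
Product: 2 cis-cyclohex-2-ene-1,4-diyl diacetate (meso)
Conditions: Pd(OAc)2 (5 mol %), LiCl (20 mol %), LiOAc, p-benzoquinone, AcOH, 25 °C
Reagents that add atoms: acetic acid, CC(=O)O
Why: Palladium-catalysed 1,4-diacetoxylation of a 1,3-diene, in which acetate opens the π-allylpalladium intermediate from the face opposite to the metal when chloride blocks the coordination site, so the two acetoxy groups should end cis.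

Step 2
Reactants: 2 cis-cyclohex-2-ene-1,4-diyl diacetate; 3 dimethyl malonate
Product: 4 dimethyl 2-[(1R,4S)-4-acetoxycyclohex-2-en-1-yl]malonate
Conditions: NaH (1.0 equiv), [Pd(C3H5)Cl]2 (2.5 mol %), (S,S)-DACH-phenyl Trost ligand (7.5 mol %), THF, 0 °C
Reagents that add atoms: none
Why: Trost asymmetric allylic alkylation (desymmetrisation): the ligand selects one enantiotopic acetate for ionisation and malonate attacks the π-allyl complex anti to palladium, so net retention gives the cis product and sets C5.

Step 3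
Reactants: 4 dimethyl 2-[(1R,4S)-4-acetoxycyclohex-2-en-1-yl]malonate
Product: 5 dimethyl 2-[(1R,4S)-4-hydroxycyclohex-2-en-1-yl]malonate
Conditions: K2CO3 (0.2 equiv), MeOH, 0 °C
Reagents that add atoms: none
Why: Methoxide-catalysed transesterification removes the allylic acetate; the dimethyl malonate is degenerate under these conditions and no stereocentre is touched.

Step 4
Reactants: 5 dimethyl 2-[(1R,4S)-4-hydroxycyclohex-2-en-1-yl]malonate
Product: 6 dimethyl 2-[(1R)-4-oxocyclohex-2-en-1-yl]malonate
Conditions: MnO2 (10 equiv), CH2Cl2, 25 °C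
Reagents that add atoms: none
Why: MnO2 oxidises the allylic alcohol selectively to the enone; C5 is γ to the carbonyl and should not epimerise under neutral conditions.

Step 5
Reactants: 6 dimethyl 2-[(1R)-4-oxocyclohex-2-en-1-yl]malonate
Product: 8 dimethyl 2-[(1S)-2-methyl-4-oxocyclohex-2-en-1-yl]malonate, via silyl enol ether 7 (not isolated)
Conditions: MeMgBr (2.2 equiv), CuBr·SMe2 (10 mol %), Me3SiCl (2.5 equiv), THF, −78 °C; NaHCO3 wash; then Pd(OAc)2 (10 mol %), O2 (1 atm), DMSO, 25 °C
Reagents that add atoms: methylmagnesium bromide, C[Mg]Br; chlorotrimethylsilane, C[Si](C)(C)Cl (silyl group present only in 7)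
Why: Copper-catalysed conjugate methylation with silyl trapping, then Saegusa–Ito dehydrogenation of the silyl enol ether, re-forms the enone with the methyl group on C10; the transient C10 stereocentre is erased and the Grignard equivalent taken up by the malonate C–H is released on work-up.

Step 6
Reactants: 8 dimethyl 2-[(1S)-2-methyl-4-oxocyclohex-2-en-1-yl]malonate
Product: 9 dimethyl 2-[(1S,2S)-2-methyl-4-oxo-2-vinylcyclohexyl]malonate
Conditions: CH2=CHMgBr (2.5 equiv), CuBr·SMe2 (20 mol %), Me3SiCl (2.5 equiv), THF, −78 → −30 °C; then 1 M HCl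
Reagents that add atoms: vinylmagnesium bromide, C=C[Mg]Br
Why: Silyl chloride-accelerated copper-catalysed conjugate addition to the β,β-disubstituted enone should occur anti to the neighbouring C5 malonyl group (the trans rule for 4-substituted cyclohexenones), which sets quaternary C10 with vinyl trans and methyl cis to C4.

Step 7
Reactants: 9 dimethyl 2-[(1S,2S)-2-methyl-4-oxo-2-vinylcyclohexyl]malonate
Product: 10 dimethyl 2-[7-methyl-7-vinyl-1,4-dioxaspiro[4.5]decan-8-yl]malonate (configuration of 9)
Conditions: Me3SiOCH2CH2OSiMe3 (1.5 equiv), Me3SiOTf (5 mol %), CH2Cl2, −78 → −20 °C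
Reagents that add atoms: 1,2-bis(trimethylsilyloxy)ethane, C[Si](C)(C)OCCO[Si](C)(C)C
Why: Aprotic ketalisation masks the C8 ketone so that later bases meet only the malonate and the C19 carboxyl, without transesterifying the malonate.

Step 8
Reactants: 10 dimethyl 2-[7-methyl-7-vinyl-1,4-dioxaspiro[4.5]decan-8-yl]malonate
Product: 12 dimethyl 2-[7-formyl-7-methyl-1,4-dioxaspiro[4.5]decan-8-yl]malonate, via ozonide 11 (not isolated)
Conditions: O3, CH2Cl2, −78 °C; then Me2S, −78 → 25 °C
Reagents that add atoms: ozone, [O-][O+]=O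
Why: Ozonolysis of the only alkene through the secondary ozonide and reductive work-up gives the C1 aldehyde on quaternary C10; no stereocentre is affected.

Step 9
Reactants: 12 dimethyl 2-[7-formyl-7-methyl-1,4-dioxaspiro[4.5]decan-8-yl]malonate; 13 triphenyl(vinyl)phosphonium bromide
Product: 15 dimethyl 8,8-(ethylenedioxy)-10β-methyl-5αH-decal-1-ene-4,4-dicarboxylate (trans ring fusion), via phosphonium ylide 14 (not isolated)
Conditions: NaH (1.05 equiv), THF, 0 °C; 13 (1.2 equiv), 0 → 66 °C
Reagents that add atoms: none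
Why: The sodium malonate of 12 adds in Michael fashion to the vinylphosphonium salt (C3–C4 bond); the resulting ylide 14, a carbanion at C2, attacks the aldehyde C1 and the oxaphosphetane collapses to the C1=C2 alkene and Ph3PO (C1–C2 bond), so both bonds and ring A arise in one flask. The closest known reaction is the Schweizer annulation of carbonyl-tethered malonate anions with vinyltriphenylphosphonium bromide to give cycloalkenes. Ring A closes by 6-exo-trig attack of the ylide carbon on the aldehyde carbonyl, and the trans ring fusion is inherited from the trans-diequatorial C5 malonyl and C10 formyl groups set in steps 2 and 6. No new stereocentre is formed, because C4 carries two identical ester groups and C1 and C2 become sp2. The step needs C-alkylation of the malonate and Wittig closure faster than proton transfer to the ylide; the substrate secures this because the malonate C–H is its only acidic site (the aldehyde on quaternary C10 cannot enolise, the ketone is a dioxolane) and because ylide and aldehyde are held 1,6 to each other on the ring.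

Step 10
Reactants: 15 dimethyl 8,8-(ethylenedioxy)-10β-methyl-5αH-decal-1-ene-4,4-dicarboxylate
Product: 16 dimethyl 8,8-(ethylenedioxy)-10β-methyl-5αH-trans-decalin-4,4-dicarboxylate
Conditions: H2 (1 atm), Pd/C (10 %), EtOAc, 25 °C
Reagents that add atoms: none
Why: Heterogeneous hydrogenation saturates the disubstituted C1=C2 alkene; esters and dioxolane are inert and no stereocentre is formed.

Step 11
Reactants: 16 dimethyl 8,8-(ethylenedioxy)-10β-methyl-5αH-trans-decalin-4,4-dicarboxylate
Product: 18 8,8-(ethylenedioxy)-10β-methyl-5αH-trans-decalin-4-carboxylic acid (C4 epimers), via malonic diacid 17 (not isolated)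
Conditions: KOH (6 equiv), MeOH–H2O, 70 °C; 1 M HCl to pH 3 at 0 °C; then pyridine–toluene, 110 °C
Reagents that add atoms: potassium hydroxide, [K+].[OH-]
Why: Saponification of the geminal diester and thermal decarboxylation of the malonic acid leave one carboxyl on C4; the C4 configuration is irrelevant here because it is set in step 12.

Step 12
Reactants: 18 8,8-(ethylenedioxy)-10β-methyl-5αH-trans-decalin-4-carboxylic acid
Product: 20 4α,10β-dimethyl-8-oxo-5αH-trans-decalin-4β-carboxylic acid, via methylated ketal acid 19 (not isolated)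
Conditions: LiN(iPr)2 (2.5 equiv), THF–DMPU, 0 → 40 °C; MeI (3 equiv), 0 °C; then 2 M HCl, THF, 25 °C
Reagents that add atoms: iodomethane, CI; water, O
Why: α-Alkylation of the carboxylic acid dianion: the exocyclic enediolate at C4 of the trans-decalin should be methylated from the α (equatorial) face, away from the axial 10β-methyl group, giving 4α-CH3 and 4β-CO2H; the acidic work-up hydrolyses the dioxolane.

Step 13
Reactants: 20 4α,10β-dimethyl-8-oxo-5αH-trans-decalin-4β-carboxylic acid
Product: 22 4α,10β-dimethyl-8-oxo-5αH-trans-decalin-4β-carboxylic acid 6β-lactone (8-oxo 19,6β-lactone), via enone acid 21 (not isolated)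
Conditions: Pd(O2CCF3)2 (5 mol %), DMSO (10 mol %), O2 (1 atm), AcOH, 80 °C
Reagents that add atoms: none
Why: Palladium-catalysed aerobic α,β-dehydrogenation (palladium enolate, β-hydride elimination) can only desaturate C7–C6 because C10 bears no hydrogen; the axial 4β-carboxyl then adds to C6 of the enone by a 5-exo-trig oxa-Michael addition from the only face it can reach, which sets 6β-O.

Step 14
Reactants: 22 8-oxo 19,6β-lactone; 23 allyl bromide
Product: 25 9-allyl derivative of 22 (C9 epimers), via ring-opened allyl enone acid 24 (not isolated)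
Conditions: LiN(iPr)2 (2.2 equiv), THF, −78 °C; 23 (1.2 equiv), −78 → −20 °C; 1 M HCl; then Et3N (10 mol %), CH2Cl2, 25 °C
Reagents that add atoms: none
Why: Enolate alkylation: the first equivalent of base opens the β-acyloxy ketone by E1cB elimination to the enone carboxylate, the second gives the cross-conjugated α′-enolate at C9 (the only α′ site), which is C-allylated, and the carboxyl re-adds to C6 after acidification; the C9 configuration is not needed because C9 is enolised again in step 15.

Step 15
Reactants: 25 9-allyl derivative of 22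
Product: 27 9β-allyl-9α-hydroxy derivative of 22, via ring-opened hydroxy enone acid 26 (not isolated)
Conditions: KN(SiMe3)2 (2.3 equiv), THF, −78 → −40 °C; 3-phenyl-2-(phenylsulfonyl)oxaziridine (1.3 equiv), −78 °C; 1 M HCl; then Et3N (10 mol %), CH2Cl2, 25 °C
Reagents that add atoms: 3-phenyl-2-(phenylsulfonyl)oxaziridine, O=S(=O)(N1OC1c1ccccc1)c1ccccc1
Why: Davis hydroxylation of the regenerated tetrasubstituted C9 enolate; the oxaziridine should approach the α face, anti to the axial 10β-methyl group, which gives 9α-OH and leaves C11 β.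

Step 16
Reactants: 27 9β-allyl-9α-hydroxy derivative of 22
Product: 29 9α-hydroxy-9β-(3-hydroxypropyl) derivative of 22, via alkylborane 28 (not isolated)
Conditions: 9-BBN (2.5 equiv), THF, 0 → 25 °C; then 30 % H2O2, pH 7 phosphate buffer, 0 °C
Reagents that add atoms: hydrogen peroxide, OO; 9-borabicyclo[3.3.1]nonane, B1C2CCCC1CCC2 (boron present only in 28)
Why: Anti-Markovnikov hydroboration of the terminal alkene by 9-BBN, which should leave the hindered ketone and the lactone alone, and oxidation with retention give the primary C13 alcohol.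

Step 17
Reactants: 29 9α-hydroxy-9β-(3-hydroxypropyl) derivative of 22
Product: 31 8-oxo-14,15,16,17-tetranorlabdane-19,6β:13,9α-diolide, via lactol 30 (not isolated)
Conditions: TEMPO (20 mol %), PhI(OAc)2 (2.5 equiv), CH2Cl2, 25 °C
Reagents that add atoms: none
Why: Oxoammonium (TEMPO) oxidation of the primary alcohol gives the aldehyde, which closes onto the tertiary 9α-OH as the five-membered lactol and is oxidised again to the γ-lactone; this makes the C9–O–C13 ring without touching C9.

Step 18
Reactants: 31 8-oxo-14,15,16,17-tetranorlabdane-19,6β:13,9α-diolide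
Product: 32 8β-hydroxy-14,15,16-trinorlabdane-19,6β:13,9α-diolide (8α-methyl)
Conditions: MeMgBr (1.5 equiv), CeCl3 (1.5 equiv), THF, −78 °C; then aq. NH4Cl
Reagents that add atoms: methylmagnesium bromide, C[Mg]Br
Why: Cerium-mediated Grignard addition to the ketone, the most electrophilic carbonyl; attack should come from the α (equatorial) face because the axial β trajectory is blocked by the 10β-methyl group and the 6β-oxygen, which gives 8β-OH and 8α-CH3.

Step 19
Reactants: 32 8β-hydroxy-14,15,16-trinorlabdane-19,6β:13,9α-diolide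
Product: 33 9α,13-epoxy-8β-hydroxy-15,16-dinorlabd-13(14)-en-19,6β-olide (exocyclic enol ether)
Conditions: Cp2TiMe2 (3 equiv), toluene, 70 °C, dark
Reagents that add atoms: dimethyltitanocene, C[Ti](C)(C1C=CC=C1)C1C=CC=C1
Why: Petasis methylenation through Cp2Ti=CH2 converts the accessible 9α,13-lactone carbonyl into the exocyclic enol ether, while the C19 carbonyl, flanked by quaternary C4 in the bridged lactone, should be too hindered to react.

Step 20
Reactants: 33 9α,13-epoxy-8β-hydroxy-15,16-dinorlabd-13(14)-en-19,6β-olide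
Product: 35 C13 spiro-cyclobutanone (C13 is C3 of a cyclobutan-1-one ring), via dichlorocyclobutanone 34 (not isolated)
Conditions: Cl3CCOCl (2 equiv), Zn–Cu couple, Et2O, 25 °C; then Zn, AcOH, 25 °C
Reagents that add atoms: trichloroacetyl chloride, ClC(Cl)(Cl)C(Cl)=O
Why: (2+2) Cycloaddition of dichloroketene to the electron-rich enol ether (the CH2 terminus bonds to the ketene carbonyl carbon, C13 to CCl2) and reductive dechlorination give the spiro cyclobutanone, in which C13 bears two equivalent CH2 arms and is not yet stereogenic.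

Step 21
Reactants: 35 C13 spiro-cyclobutanone
Product: 36 (13S)-9α,13-epoxy-8β-hydroxylabdane-19,6β:16,15-diolide (target)
Conditions: (R)-3,3′-di(pyren-1-yl)-H8-BINOL phosphoric acid (10 mol %), 30 % H2O2 (1.5 equiv), CHCl3, −40 °C
Reagents that add atoms: hydrogen peroxide, OO
Why: Catalytic asymmetric Baeyer–Villiger oxidation of a prochiral 3,3-disubstituted cyclobutanone: the chiral phosphoric acid organises the Criegee adduct so that one of the two diastereotopic CH2 groups migrates, oxygen enters between C15 and C16, and C13 is set as S under catalyst control.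

**Compound list**
1 | cyclohexa-1,3-diene | C1=CC=CCC1 | starting material
2 | cis-cyclohex-2-ene-1,4-diyl diacetate (meso) | CC(=O)O[C@H]1C=C[C@@H](OC(C)=O)CC1 | intermediate
3 | dimethyl malonate | COC(=O)CC(=O)OC | starting material
4 | dimethyl 2-[(1R,4S)-4-acetoxycyclohex-2-en-1-yl]malonate (1,4-cis) | CC(=O)O[C@@H]1C=C[C@H](C(C(=O)OC)C(=O)OC)CC1 | intermediate
5 | dimethyl 2-[(1R,4S)-4-hydroxycyclohex-2-en-1-yl]malonate | O[C@@H]1C=C[C@H](C(C(=O)OC)C(=O)OC)CC1 | intermediate
6 | dimethyl 2-[(1R)-4-oxocyclohex-2-en-1-yl]malonate | O=C1C=C[C@H](C(C(=O)OC)C(=O)OC)CC1 | intermediate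
7 | dimethyl 2-[(1R,2S)-2-methyl-4-(trimethylsilyloxy)cyclohex-3-en-1-yl]malonate (trans) | C[Si](C)(C)OC1=C[C@@H](C)[C@H](C(C(=O)OC)C(=O)OC)CC1 | intermediate
8 | dimethyl 2-[(1S)-2-methyl-4-oxocyclohex-2-en-1-yl]malonate | O=C1C=C(C)[C@H](C(C(=O)OC)C(=O)OC)CC1 | intermediate
9 | dimethyl 2-[(1S,2S)-2-methyl-4-oxo-2-vinylcyclohexyl]malonate (malonyl cis to methyl; trans to vinyl) | O=C1CC[C@@H](C(C(=O)OC)C(=O)OC)[C@](C)(C=C)C1 | intermediate
10 | dimethyl 2-[7-methyl-7-vinyl-1,4-dioxaspiro[4.5]decan-8-yl]malonate (ethylene ketal of 9) | O1CCOC12CC[C@@H](C(C(=O)OC)C(=O)OC)[C@](C)(C=C)C2 | intermediate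
11 | secondary ozonide of 10 (1,2,4-trioxolan-3-yl in place of vinyl) | O1CCOC12CC[C@@H](C(C(=O)OC)C(=O)OC)[C@](C)(C3OCOO3)C2 | intermediate
12 | dimethyl 2-[7-formyl-7-methyl-1,4-dioxaspiro[4.5]decan-8-yl]malonate (formyl trans to malonyl) | O1CCOC12CC[C@@H](C(C(=O)OC)C(=O)OC)[C@](C)(C=O)C2 | intermediate
13 | triphenyl(vinyl)phosphonium bromide | C=C[P+](c1ccccc1)(c1ccccc1)c1ccccc1.[Br-] | starting material
14 | phosphonium ylide: 12 with CH2CH=PPh3 on the malonate carbon C4 | O1CCOC12CC[C@@H](C(CC=P(c3ccccc3)(c3ccccc3)c3ccccc3)(C(=O)OC)C(=O)OC)[C@](C)(C=O)C2 | intermediate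
15 | dimethyl 8,8-(ethylenedioxy)-10β-methyl-5αH-decal-1-ene-4,4-dicarboxylate (trans-fused) | O1CCOC12CC[C@@H]3[C@](C)(C=CCC3(C(=O)OC)C(=O)OC)C2 | intermediate
16 | dimethyl 8,8-(ethylenedioxy)-10β-methyl-5αH-trans-decalin-4,4-dicarboxylate | O1CCOC12CC[C@@H]3[C@](C)(CCCC3(C(=O)OC)C(=O)OC)C2 | intermediate
17 | 8,8-(ethylenedioxy)-10β-methyl-5αH-trans-decalin-4,4-dicarboxylic acid | O1CCOC12CC[C@@H]3[C@](C)(CCCC3(C(=O)O)C(=O)O)C2 | intermediate
18 | 8,8-(ethylenedioxy)-10β-methyl-5αH-trans-decalin-4-carboxylic acid (C4 epimers) | O1CCOC12CC[C@@H]3[C@](C)(CCCC3C(=O)O)C2 | intermediate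
19 | 8,8-(ethylenedioxy)-4α,10β-dimethyl-5αH-trans-decalin-4β-carboxylic acid | O1CCOC12CC[C@@H]3[C@](C)(CCC[C@]3(C)C(=O)O)C2 | intermediate
20 | 4α,10β-dimethyl-8-oxo-5αH-trans-decalin-4β-carboxylic acid | O=C1CC[C@@H]2[C@](C)(CCC[C@]2(C)C(=O)O)C1 | intermediate
21 | 4α,10β-dimethyl-8-oxo-5αH-decal-6-ene-4β-carboxylic acid | O=C1C=C[C@@H]2[C@](C)(CCC[C@]2(C)C(=O)O)C1 | intermediate
22 | 4α,10β-dimethyl-8-oxo-5αH-trans-decalin-4β-carboxylic acid 6β-lactone (8-oxo 19,6β-lactone) | O=C1C[C@H]2OC(=O)[C@@]3(C)CCC[C@@](C)([C@@H]23)C1 | intermediate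
23 | allyl bromide | C=CCBr | starting material
24 | 9-allyl derivative of 21 (C9 epimers) | O=C1C=C[C@@H]2[C@](C)(CCC[C@]2(C)C(=O)O)C1CC=C | intermediate
25 | 9-allyl derivative of 22 (C9 epimers) | O=C1C[C@H]2OC(=O)[C@@]3(C)CCC[C@@](C)([C@@H]23)C1CC=C | intermediate
26 | 9β-allyl-9α-hydroxy derivative of 21 | O=C1C=C[C@@H]2[C@](C)(CCC[C@]2(C)C(=O)O)[C@@]1(O)CC=C | intermediate
27 | 9β-allyl-9α-hydroxy derivative of 22 | O=C1C[C@H]2OC(=O)[C@@]3(C)CCC[C@@](C)([C@@H]23)[C@@]1(O)CC=C | intermediate
28 | 27 with 9-borabicyclo[3.3.1]nonan-9-yl on the terminal side-chain carbon C13 | O=C1C[C@H]2OC(=O)[C@@]3(C)CCC[C@@](C)([C@@H]23)[C@@]1(O)CCCB1C2CCCC1CCC2 | intermediate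
29 | 9α-hydroxy-9β-(3-hydroxypropyl) derivative of 22 | O=C1C[C@H]2OC(=O)[C@@]3(C)CCC[C@@](C)([C@@H]23)[C@@]1(O)CCCO | intermediate
30 | 9α,13-epoxy-13-hydroxy lactol of 29 (C13 epimers) | O=C1C[C@H]2OC(=O)[C@@]3(C)CCC[C@@](C)([C@@H]23)[C@@]12CCC(O)O2 | intermediate
31 | 8-oxo-14,15,16,17-tetranorlabdane-19,6β:13,9α-diolide | O=C1C[C@H]2OC(=O)[C@@]3(C)CCC[C@@](C)([C@@H]23)[C@@]12CCC(=O)O2 | intermediate
32 | 8β-hydroxy-14,15,16-trinorlabdane-19,6β:13,9α-diolide (8α-methyl) | C[C@]1(O)C[C@H]2OC(=O)[C@@]3(C)CCC[C@@](C)([C@@H]23)[C@@]12CCC(=O)O2 | intermediate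
33 | 9α,13-epoxy-8β-hydroxy-15,16-dinorlabd-13(14)-en-19,6β-olide | C[C@]1(O)C[C@H]2OC(=O)[C@@]3(C)CCC[C@@](C)([C@@H]23)[C@@]12CCC(=C)O2 | intermediate
34 | C13 spiro-2,2-dichlorocyclobutan-1-one adduct of 33 (C13 epimers; CCl2 on C13) | C[C@]1(O)C[C@H]2OC(=O)[C@@]3(C)CCC[C@@](C)([C@@H]23)[C@@]12CCC1(CC(=O)C1(Cl)Cl)O2 | intermediate
35 | C13 spiro-cyclobutanone (C13 is C3 of a cyclobutan-1-one ring) | C[C@]1(O)C[C@H]2OC(=O)[C@@]3(C)CCC[C@@](C)([C@@H]23)[C@@]12CCC1(CC(=O)C1)O2 | intermediate
36 | (13S)-9α,13-epoxy-8β-hydroxylabdane-19,6β:16,15-diolide | C[C@]1(O)C[C@H]2OC(=O)[C@@]3(C)CCC[C@@](C)([C@@H]23)[C@@]12CC[C@]1(COC(=O)C1)O2 | target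

Total step count: 21. Longest linear sequence: 21 steps (from 1).

**Steps most likely to fail**

Step 21. The catalyst may discriminate poorly between the two CH2 groups of the spiro cyclobutanone (mismatched pairing with the remote decalin), or the acid may open the 3-alkoxycyclobutanone ring. The fallback sets out from 33: the dichloroketene cycloaddition is run without dechlorination and the two C13-epimeric dichlorocyclobutanones are separated by chromatography. The epimer with the CCl2 carbon on the C8 side of the tetrahydrofuran ring, dichlorocyclobutanone F1, is oxidised with NaHCO3-buffered mCPBA. The non-halogenated CH2 should migrate, giving dichloro dilactone F2, and Zn/AcOH then returns to the route at 36. C13 is then fixed by separation of diastereomers and the lactone orientation by the chlorine atoms.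

Step 9. The Wittig closure onto the hindered neopentyl aldehyde may be slow, so that the ylide is lost by proton transfer or the Michael addition reverts. The fallback sets out from 10: C-allylation of the malonate (NaH, 23, THF) gives allyl malonate F6. Ring-closing metathesis with the second-generation Grubbs catalyst between the C10 vinyl group and the allyl group then returns to the route at 15. Here C3–C4 and C1–C2 are made in two separate steps.

Step 14. The E1cB opening may be incomplete, the carboxylate may be O-allylated, or deprotonation at the neopentyl C9 may be slow. The fallback sets out from 20: esterification (Me3SiCHN2, MeOH–toluene) gives methyl ester F3. The Pd(O2CCF3)2/DMSO/O2 dehydrogenation of step 13 gives enone ester F4, which cannot lactonise. Ordinary monoanion allylation (LiN(iPr)2, 23, THF, −78 °C) gives 9-allyl enone ester F5. LiI in pyridine at reflux cleaves the hindered methyl ester at the methyl carbon and the carboxylate closes onto C6, returning to the route at 25.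

**Further compounds**
F1 | step 21 | C13 spiro-2,2-dichlorocyclobutanone, single epimer with CCl2 on the C8 side | C[C@]1(O)C[C@H]2OC(=O)[C@@]3(C)CCC[C@@](C)([C@@H]23)[C@@]12CC[C@]1(CC(=O)C1(Cl)Cl)O2
F2 | step 21 | 14,14-dichloro derivative of 36 | C[C@]1(O)C[C@H]2OC(=O)[C@@]3(C)CCC[C@@](C)([C@@H]23)[C@@]12CC[C@]1(COC(=O)C1(Cl)Cl)O2
F3 | step 14 | methyl 4α,10β-dimethyl-8-oxo-5αH-trans-decalin-4β-carboxylate | O=C1CC[C@@H]2[C@](C)(CCC[C@]2(C)C(=O)OC)C1
F4 | step 14 | methyl 4α,10β-dimethyl-8-oxo-5αH-decal-6-ene-4β-carboxylate | O=C1C=C[C@@H]2[C@](C)(CCC[C@]2(C)C(=O)OC)C1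
F5 | step 14 | 9-allyl derivative of F4 (C9 epimers) | O=C1C=C[C@@H]2[C@](C)(CCC[C@]2(C)C(=O)OC)C1CC=C
F6 | step 9 | dimethyl 2-allyl-2-[7-methyl-7-vinyl-1,4-dioxaspiro[4.5]decan-8-yl]malonate | O1CCOC12CC[C@@H](C(CC=C)(C(=O)OC)C(=O)OC)[C@](C)(C=C)C2
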